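**Retrosynthetic overview**

1. Target 23 ⇐ acid 18 + [2-(furan-3-yl)ethyl]zinc iodide 21 (acylation at C9). 18 ⇐ lactone 14 by C7 acetylation, alkyne hydration (C8 ketone) and hydrogenation (C2=C3 alkene, benzyl ester).
2. Key disconnection: the lactone bonds C19–C4 and O–C6 ⇐ cyclohex-2-enol 10 (C2–OH, C3=C4) carrying a C6–C7 trans-epoxide, plus Me2NCH(OMe)2. The reaction is a [2,3]-sigmatropic formamide-acetal (Büchi) rearrangement followed in the same flask by epoxide opening through the amide oxygen.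
3. Enabling feature: the lactone carbonyl carbon sits on quaternary C4 of the cyclohexane (ring A), 1,3 to C2 through C3, and the lactone oxygen on C6 is vicinal to the C7 acetoxy carbon. An allylic oxygen on C2 can therefore carry the one-carbon unit to C4 and finish as the ring oxygen on C6 by opening a C6–C7 epoxide.
4. 10 ⇐ enone 8 (Shi epoxidation, CBS reduction) ⇐ Diels–Alder adduct 5 (Takai, Sonogashira, Saegusa–Ito) ⇐ diene 4 + dienophile 2.
5. Ring order: ring A first, by the asymmetric Diels–Alder reaction (sets C5, C10); lactone ring B second, in the key step (sets C4 and C6; C7 comes from the epoxide).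

Key step: step 9

Remark on locants: labdane-type numbering of the target is used. Ring A = C1–C5 and C10; C19 = lactone carbonyl on C4; C6 = lactone carbinol carbon; C7 = acetoxy carbon; C8 = methyl ketone; C9 = furylpropanoyl carbonyl; C18 and C20 = methyls on C4 and C10.

Assumption: the sense of induction of the oxazaborolidine-based catalyst in step 8 is assigned from its usual transition-state model; if it proves opposite, the antipodal catalyst is used.

**Route**

Step 1
Reactants: 1 benzyl tiglate (benzyl (E)-2-methylbut-2-enoate)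
Product: 2 benzyl (E)-2-methyl-4-oxobut-2-enoate
Conditions: SeO2 (1.2 equiv), 1,4-dioxane, 100 °C
Reagents that add atoms: selenium dioxide, O=[Se]=O
Why: Riley oxidation, in which the ene/[2,3] sequence of SeO2 should oxidise the γ-methyl of the enoate to the aldehyde with retention of the E geometry.

Step 2
Reactants: 3 (E)-pent-3-en-2-one
Product: 4 triisopropyl{[(3E)-penta-1,3-dien-2-yl]oxy}silane
Conditions: TIPSOTf, Et3N, Et2O, 0 °C
Reagents that add atoms: triisopropylsilyl trifluoromethanesulfonate, CC(C)[Si](C(C)C)(C(C)C)OS(=O)(=O)C(F)(F)F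
Why: Soft enolisation of the methyl ketone on its methyl side with a silyl triflate and an amine should give the 2-silyloxy diene without touching the E-alkene.

Step 3
Reactants: 2 benzyl (E)-2-methyl-4-oxobut-2-enoate; 4 triisopropyl{[(3E)-penta-1,3-dien-2-yl]oxy}silane
Product: 5 benzyl (1S,5S,6S)-6-formyl-1,5-dimethyl-3-[(triisopropylsilyl)oxy]cyclohex-3-ene-1-carboxylate
Conditions: 3,3-diphenyl-1-(o-tolyl)tetrahydro-1H,3H-pyrrolo[1,2-c][1,3,2]oxazaborole protonated by Tf2NH (20 mol %, enantiomer giving the 1S,5S,6S adduct), CH2Cl2, −78 → −40 °C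
Reagents that add atoms: none
Why: Catalytic asymmetric Diels–Alder reaction in which the cationic oxazaborolidine binds the formyl group, so the unsubstituted diene terminus (future C1) should attack C10 (β to the aldehyde) and the methyl-bearing terminus should join C5; suprafacial addition to the E-dienophile fixes formyl trans to the benzyl ester (C5 and C10), the catalyst face selection fixes the absolute configuration, and the endo-derived C4 centre is erased in step 6.

Step 4
Reactants: 5 Diels–Alder adduct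
Product: 6 benzyl (1S,5R,6R)-6-[(E)-2-iodoethenyl]-1,5-dimethyl-3-[(triisopropylsilyl)oxy]cyclohex-3-ene-1-carboxylate
Conditions: CrCl2 (6 equiv), CHI3 (2 equiv), THF, 0 °C
Reagents that add atoms: iodoform, IC(I)I
Why: Takai olefination, in which the geminal dichromium species from CHI3 adds to the aldehyde and eliminates to the E-vinyl iodide under non-basic conditions that should leave the α-stereocentre C5 and the silyl enol ether intact.

Step 5
Reactants: 6 E-vinyl iodide
Product: 7 benzyl (1S,5R,6S)-1,5-dimethyl-3-[(triisopropylsilyl)oxy]-6-[(E)-4-(trimethylsilyl)but-1-en-3-yn-1-yl]cyclohex-3-ene-1-carboxylate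
Conditions: ethynyltrimethylsilane, PdCl2(PPh3)2 (3 mol %), CuI (6 mol %), Et3N, THF, 23 °C
Reagents that add atoms: ethynyltrimethylsilane, C#C[Si](C)(C)C
Why: Sonogashira coupling proceeds with retention of alkene geometry, and the silyl enol ether and the hindered benzyl ester should be inert to the amine base.

Step 6
Reactants: 7 silyl enol ether enyne
Product: 8 benzyl (1S,2S)-1,3-dimethyl-5-oxo-2-[(E)-4-(trimethylsilyl)but-1-en-3-yn-1-yl]cyclohex-3-ene-1-carboxylate
Conditions: Pd(OAc)2 (1.1 equiv), MeCN, 40 °C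
Reagents that add atoms: none
Why: Saegusa–Ito oxidation, in which the palladium enolate formed at C3 can only β-eliminate toward C4–H, so the 3-methylcyclohex-2-enone should form regiospecifically while the C4 centre is erased.

Step 7
Reactants: 8 enone enyne
Product: 9 benzyl (1S,2S)-1,3-dimethyl-5-oxo-2-{(2R,3R)-3-[(trimethylsilyl)ethynyl]oxiran-2-yl}cyclohex-3-ene-1-carboxylate
Conditions: 1,2:4,5-di-O-isopropylidene-β-D-erythro-2,3-hexodiulo-2,6-pyranose (D-fructose-derived Shi ketone, 30 mol %), Oxone (KHSO5), K2CO3, Bu4NHSO4, MeCN/dimethoxymethane/aqueous buffer (pH 10.5), 0 °C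
Reagents that add atoms: potassium peroxymonosulfate (Oxone), [K+].[O-]S(=O)(=O)OO
Why: Shi epoxidation, in which the chiral dioxirane should epoxidise the E-enyne alkene in preference to the electron-poor enone alkene and the spiro transition state of the D-fructose-derived ketone should give the (R,R)-trans-epoxide (C6, C7) under reagent control.

Step 8
Reactants: 9 epoxy enone
Product: 10 benzyl (1S,2S,5S)-5-hydroxy-1,3-dimethyl-2-{(2R,3R)-3-[(trimethylsilyl)ethynyl]oxiran-2-yl}cyclohex-3-ene-1-carboxylate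
Conditions: (R)-2-methyl-CBS-oxazaborolidine ((R)-1-methyl-3,3-diphenyltetrahydro-1H,3H-pyrrolo[1,2-c][1,3,2]oxazaborole, 30 mol %), catecholborane, toluene, −78 °C
Reagents that add atoms: none
Why: Corey–Bakshi–Shibata reduction in which the alkenyl arm acts as the large group, so the (R)-catalyst should give the (S)-carbinol at C2 (hydroxyl on the ring face that carries the C5 side chain) while the hindered ester, the epoxide and the alkyne are untouched at −78 °C.

Step 9
Reactants: 10 epoxy cyclohex-2-enol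
Product: 14 benzyl (1S,3aS,7S,7aR)-1-[(1R)-1-hydroxy-3-(trimethylsilyl)prop-2-yn-1-yl]-3a,7-dimethyl-3-oxo-1,3,3a,6,7,7a-hexahydro-2-benzofuran-7-carboxylate, via mixed formamide acetal 11 (not isolated), via epoxy amide 12 (not isolated), via cyclic iminium ether 13 (not isolated)
Conditions: Me2NCH(OMe)2 (3 equiv), xylenes, 140 °C, MeOH distilled off; then (+)-camphorsulfonic acid (2 equiv), THF/H2O, 23 °C
Reagents that add atoms: N,N-dimethylformamide dimethyl acetal, COC(OC)N(C)C; water, O
Why: Transacetalisation of the C2 carbinol and loss of methanol give an alkoxy(dimethylamino)carbene whose [2,3]-sigmatropic shift (Büchi rearrangement) joins the carbene carbon C19 to C4 across C3=C4 while the C2 oxygen becomes the amide carbonyl oxygen; on acidification this oxygen opens the neighbouring epoxide at C6 to a cyclic iminium ether that water hydrolyses to the lactone. The closest known reaction types are the formamide-acetal rearrangement of cyclohex-2-enols to cyclohex-2-ene-1-carboxamides with a quaternary C1, and the lactonisation of γ,δ-epoxy amides through the amide oxygen. The only ring closed is the lactone, by 5-exo-tet opening of the epoxide at C6 (ring O–C19–C4–C5–C6). C4 is set by the suprafacial course of the sigmatropic shift, which delivers C19 to the face that carried the C2 hydroxyl (the face of the C5 side chain); C6 is set by SN2 inversion of the (6R,7R)-epoxide, and C7 keeps its epoxide configuration. The step needs the shift to outrun elimination of the acetal to a cyclohexadiene, and needs exo rather than endo (C7) opening of the epoxide. The first should be secured by the five-membered transition state open to the pseudoaxial carbene and by the absence of any enolisable ketone that could condense with the acetal; the second by the cis arrangement of amide and side chain on ring A and by the inductively electron-poor alkynyl-substituted C7, which disfavours cationic endo opening.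

Step 10
Reactants: 14 hydroxy lactone
Product: 15 benzyl (1S,3aS,7S,7aR)-1-[(1R)-1-hydroxyprop-2-yn-1-yl]-3a,7-dimethyl-3-oxo-1,3,3a,6,7,7a-hexahydro-2-benzofuran-7-carboxylate
Conditions: K2CO3 (0.2 equiv), MeOH, 0 °C
Reagents that add atoms: none
Why: Methanolysis of the alkynyl C–Si bond is fast with catalytic carbonate at 0 °C, conditions under which the hindered benzyl ester and the γ-lactone should persist.

Step 11
Reactants: 15 propargylic alcohol
Product: 16 benzyl (1S,3aS,7S,7aR)-1-[(1R)-1-(acetyloxy)prop-2-yn-1-yl]-3a,7-dimethyl-3-oxo-1,3,3a,6,7,7a-hexahydro-2-benzofuran-7-carboxylate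
Conditions: Ac2O, pyridine, DMAP (cat.), CH2Cl2, 0 → 23 °C
Reagents that add atoms: acetic anhydride, CC(=O)OC(C)=O
Why: Standard DMAP-catalysed acylation of the secondary propargylic alcohol, with no change at C7.

Step 12
Reactants: 16 propargylic acetate
Product: 17 benzyl (1S,3aS,7S,7aR)-1-[(1S)-1-(acetyloxy)-2-oxopropyl]-3a,7-dimethyl-3-oxo-1,3,3a,6,7,7a-hexahydro-2-benzofuran-7-carboxylate
Conditions: Ph3PAuCl (5 mol %), AgSbF6 (5 mol %), 1,4-dioxane/H2O, 40 °C
Reagents that add atoms: water, O
Why: Gold-catalysed hydration of a propargylic acetate, in which the acetate carbonyl adds 5-exo-dig to the gold-activated alkyne and water opens the dioxolenium ion, should give the methyl ketone (Markovnikov) with the acetate left on C7 and the stereocentre unchanged.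

Step 13
Reactants: 17 benzyl ester alkene
Product: 18 (1S,3aS,7S,7aR)-1-[(1S)-1-(acetyloxy)-2-oxopropyl]-3a,7-dimethyl-3-oxooctahydro-2-benzofuran-7-carboxylic acid
Conditions: H2 (1 atm), Pd/C (10 wt % palladium on carbon), EtOAc, 23 °C
Reagents that add atoms: none
Why: Heterogeneous hydrogenation should saturate the cis-disubstituted C2=C3 alkene and hydrogenolyse the benzyl ester in one operation; no stereocentre is formed and the ketone, acetate and lactone are inert.

Step 14
Reactants: 19 2-(furan-3-yl)ethan-1-ol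
Product: 20 3-(2-iodoethyl)furan
Conditions: I2, PPh3, imidazole, CH2Cl2, 0 → 23 °C
Reagents that add atoms: iodine, II
Why: Appel-type iodination of a primary alcohol (SN2 at a primary carbon) under conditions that the furan tolerates.

Step 15
Reactants: 20 3-(2-iodoethyl)furan
Product: 21 [2-(furan-3-yl)ethyl]zinc iodide (THF solution, used directly)
Conditions: Zn dust (activated by 1,2-dibromoethane and Me3SiCl), LiCl, THF, 40 °C
Reagents that add atoms: zinc, [Zn]
Why: Direct insertion of LiCl-activated zinc into the primary alkyl iodide should give the alkylzinc iodide, which is compatible with the furan.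

Step 16
Reactants: 18 carboxylic acid; 21 [2-(furan-3-yl)ethyl]zinc iodide
Product: 23 (1S)-1-[(1S,3aS,7S,7aR)-7-[3-(furan-3-yl)propanoyl]-3a,7-dimethyl-3-oxooctahydro-2-benzofuran-1-yl]-2-oxopropyl acetate (target), via acid chloride 22 (not isolated)
Conditions: (COCl)2, DMF (cat.), CH2Cl2, 0 → 23 °C, evaporate; then 21, Pd(PPh3)4 (5 mol %), THF, 0 → 23 °C
Reagents that add atoms: oxalyl chloride, ClC(=O)C(=O)Cl (its chlorine stays only in 22)
Why: Negishi-type acylation, in which the acid chloride adds oxidatively to zerovalent palladium and the alkylzinc iodide transmetalates faster than it can add to the methyl ketone, lactone or acetate, should give the C9 ketone without touching any stereocentre.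

**Compound list**

1 | benzyl tiglate (benzyl (E)-2-methylbut-2-enoate) | C/C=C(\C)C(=O)OCc1ccccc1 | starting material
2 | benzyl (E)-2-methyl-4-oxobut-2-enoate | O=C/C=C(\C)C(=O)OCc1ccccc1 | intermediate
3 | (E)-pent-3-en-2-one | C/C=C/C(C)=O | starting material
4 | triisopropyl{[(3E)-penta-1,3-dien-2-yl]oxy}silane | C=C(O[Si](C(C)C)(C(C)C)C(C)C)/C=C/C | intermediate
5 | benzyl (1S,5S,6S)-6-formyl-1,5-dimethyl-3-[(triisopropylsilyl)oxy]cyclohex-3-ene-1-carboxylate (formyl trans to ester, cis to both methyls) | O=C[C@H]1[C@@H](C)C=C(O[Si](C(C)C)(C(C)C)C(C)C)C[C@]1(C)C(=O)OCc2ccccc2 | intermediate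
6 | benzyl (1S,5R,6R)-6-[(E)-2-iodoethenyl]-1,5-dimethyl-3-[(triisopropylsilyl)oxy]cyclohex-3-ene-1-carboxylate | I/C=C/[C@H]1[C@@H](C)C=C(O[Si](C(C)C)(C(C)C)C(C)C)C[C@]1(C)C(=O)OCc2ccccc2 | intermediate
7 | benzyl (1S,5R,6S)-1,5-dimethyl-3-[(triisopropylsilyl)oxy]-6-[(E)-4-(trimethylsilyl)but-1-en-3-yn-1-yl]cyclohex-3-ene-1-carboxylate | C[Si](C)(C)C#C/C=C/[C@H]1[C@@H](C)C=C(O[Si](C(C)C)(C(C)C)C(C)C)C[C@]1(C)C(=O)OCc2ccccc2 | intermediate
8 | benzyl (1S,2S)-1,3-dimethyl-5-oxo-2-[(E)-4-(trimethylsilyl)but-1-en-3-yn-1-yl]cyclohex-3-ene-1-carboxylate | C[Si](C)(C)C#C/C=C/[C@H]1C(C)=CC(=O)C[C@]1(C)C(=O)OCc2ccccc2 | intermediate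
9 | benzyl (1S,2S)-1,3-dimethyl-5-oxo-2-{(2R,3R)-3-[(trimethylsilyl)ethynyl]oxiran-2-yl}cyclohex-3-ene-1-carboxylate | C[Si](C)(C)C#C[C@H]2O[C@@H]2[C@H]1C(C)=CC(=O)C[C@]1(C)C(=O)OCc3ccccc3 | intermediate
10 | benzyl (1S,2S,5S)-5-hydroxy-1,3-dimethyl-2-{(2R,3R)-3-[(trimethylsilyl)ethynyl]oxiran-2-yl}cyclohex-3-ene-1-carboxylate | C[Si](C)(C)C#C[C@H]2O[C@@H]2[C@H]1C(C)=C[C@@H](O)C[C@]1(C)C(=O)OCc3ccccc3 | intermediate
11 | mixed formamide acetal: [dimethylamino(methoxy)methyl] ether of 10 at the C2 oxygen | C[Si](C)(C)C#C[C@H]2O[C@@H]2[C@H]1C(C)=C[C@@H](OC(OC)N(C)C)C[C@]1(C)C(=O)OCc3ccccc3 | intermediate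
12 | epoxy amide: benzyl (1S,5S,6S)-5-(dimethylcarbamoyl)-1,5-dimethyl-6-{(2R,3R)-3-[(trimethylsilyl)ethynyl]oxiran-2-yl}cyclohex-3-ene-1-carboxylate | C[Si](C)(C)C#C[C@H]2O[C@@H]2[C@H]1[C@@](C)(C(=O)N(C)C)C=CC[C@]1(C)C(=O)OCc3ccccc3 | intermediate
13 | cyclic iminium ether: 14 with the lactone C=O replaced by C=N(+)Me2 | C[Si](C)(C)C#C[C@@H](O)[C@H]1OC(=[N+](C)C)[C@@]2(C)C=CC[C@](C)(C(=O)OCc3ccccc3)[C@@H]12 | intermediate
14 | benzyl (1S,3aS,7S,7aR)-1-[(1R)-1-hydroxy-3-(trimethylsilyl)prop-2-yn-1-yl]-3a,7-dimethyl-3-oxo-1,3,3a,6,7,7a-hexahydro-2-benzofuran-7-carboxylate | C[Si](C)(C)C#C[C@@H](O)[C@H]1OC(=O)[C@@]2(C)C=CC[C@](C)(C(=O)OCc3ccccc3)[C@@H]12 | intermediate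
15 | benzyl (1S,3aS,7S,7aR)-1-[(1R)-1-hydroxyprop-2-yn-1-yl]-3a,7-dimethyl-3-oxo-1,3,3a,6,7,7a-hexahydro-2-benzofuran-7-carboxylate | C#C[C@@H](O)[C@H]1OC(=O)[C@@]2(C)C=CC[C@](C)(C(=O)OCc3ccccc3)[C@@H]12 | intermediate
16 | benzyl (1S,3aS,7S,7aR)-1-[(1R)-1-(acetyloxy)prop-2-yn-1-yl]-3a,7-dimethyl-3-oxo-1,3,3a,6,7,7a-hexahydro-2-benzofuran-7-carboxylate | C#C[C@@H](OC(C)=O)[C@H]1OC(=O)[C@@]2(C)C=CC[C@](C)(C(=O)OCc3ccccc3)[C@@H]12 | intermediate
17 | benzyl (1S,3aS,7S,7aR)-1-[(1S)-1-(acetyloxy)-2-oxopropyl]-3a,7-dimethyl-3-oxo-1,3,3a,6,7,7a-hexahydro-2-benzofuran-7-carboxylate | CC(=O)[C@@H](OC(C)=O)[C@H]1OC(=O)[C@@]2(C)C=CC[C@](C)(C(=O)OCc3ccccc3)[C@@H]12 | intermediate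
18 | (1S,3aS,7S,7aR)-1-[(1S)-1-(acetyloxy)-2-oxopropyl]-3a,7-dimethyl-3-oxooctahydro-2-benzofuran-7-carboxylic acid | CC(=O)[C@@H](OC(C)=O)[C@H]1OC(=O)[C@@]2(C)CCC[C@](C)(C(=O)O)[C@@H]12 | intermediate
19 | 2-(furan-3-yl)ethan-1-ol | OCCc1ccoc1 | starting material
20 | 3-(2-iodoethyl)furan | ICCc1ccoc1 | intermediate
21 | [2-(furan-3-yl)ethyl]zinc iodide | I[Zn]CCc1ccoc1 | intermediate
22 | acid chloride of 18 (C9 carbonyl chloride) | CC(=O)[C@@H](OC(C)=O)[C@H]1OC(=O)[C@@]2(C)CCC[C@](C)(C(=O)Cl)[C@@H]12 | intermediate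
23 | (1S)-1-[(1S,3aS,7S,7aR)-7-[3-(furan-3-yl)propanoyl]-3a,7-dimethyl-3-oxooctahydro-2-benzofuran-1-yl]-2-oxopropyl acetate | CC(=O)O[C@H](C(C)=O)[C@H]1OC(=O)[C@@]2(C)CCC[C@](C)(C(=O)CCc3ccoc3)[C@@H]12 | target

**Step count and risks**

Total step count: 16. Longest linear sequence: 13 steps (steps 1, 3–13 and 16).

The three steps most likely to fail:

Step 9 (key step). The thermal carbene pathway may be diverted: the mixed acetal can eliminate to a cyclohexadiene, the sigmatropic shift onto the fully substituted C4 may be slow, and the acid stage may open the epoxide in the endo sense. The fallback sets out from 10 and comes back at 14. Alkylation of 10 (KH, Bu3SnCH2I, THF) should give the tributylstannylmethyl ether F1. Tin–lithium exchange (n-BuLi, THF, −78 °C, quenched cold) should trigger a [2,3]-Wittig–Still rearrangement that delivers a hydroxymethyl group to C4 on the same face, giving the C4-hydroxymethyl cyclohexene F2. Oxidation of the neopentyl alcohol (TEMPO, PhI(OAc)2, MeCN/H2O) should give the epoxy acid F3, and camphorsulfonic acid in CH2Cl2 should close the lactone by 5-exo opening of the epoxide to give 14.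

Step 3. Turnover may be slow and enantiofacial discrimination poor with a β,β-disubstituted enal, and the acidic catalyst may protodesilylate the diene. The fallback sets out from 2 and 4 and comes back at 9. Cycloaddition promoted by achiral EtAlCl2 (CH2Cl2, −78 °C) should give the racemic adduct, that is 5 together with its enantiomer F4. The racemate is carried through steps 4 to 6, giving the enantiomeric vinyl iodide F5, the enantiomeric enyne F6 and the enantiomeric enone F7 alongside 6, 7 and 8. The reagent-controlled epoxidation of step 7 then turns the two enantiomers into diastereomers, 9 and the ring-(1R,2R) epoxide F8, which are separated by chromatography.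

Step 8. Reagent control may be overridden by the ring stereocentres (mismatched pairing), giving the wrong facial selectivity at C2. The fallback sets out from 9 and comes back at 10. Luche reduction (NaBH4, CeCl3·7H2O, MeOH, −78 °C) is run under substrate control. If it delivers mainly the C2-epimeric alcohol F9, Mitsunobu inversion with chloroacetic acid (PPh3, DIAD, THF) should give the inverted chloroacetate F10, which thiourea/NaHCO3 (EtOH, 50 °C) should cleave to 10 without disturbing the alkynylsilane.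

Further compounds
F1 | step 9 | tributylstannylmethyl ether of 10 at the C2 oxygen | C[Si](C)(C)C#C[C@H]2O[C@@H]2[C@H]1C(C)=C[C@@H](OC[Sn](CCCC)(CCCC)CCCC)C[C@]1(C)C(=O)OCc3ccccc3
F2 | step 9 | benzyl (1S,5S,6S)-5-(hydroxymethyl)-1,5-dimethyl-6-{(2R,3R)-3-[(trimethylsilyl)ethynyl]oxiran-2-yl}cyclohex-3-ene-1-carboxylate | C[Si](C)(C)C#C[C@H]2O[C@@H]2[C@H]1[C@@](C)(CO)C=CC[C@]1(C)C(=O)OCc3ccccc3
F3 | step 9 | epoxy acid: the C4 carboxylic acid corresponding to amide 12 | C[Si](C)(C)C#C[C@H]2O[C@@H]2[C@H]1[C@@](C)(C(=O)O)C=CC[C@]1(C)C(=O)OCc3ccccc3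
F4 | step 3 | enantiomer of 5, benzyl (1R,5R,6R)-6-formyl-1,5-dimethyl-3-[(triisopropylsilyl)oxy]cyclohex-3-ene-1-carboxylate | O=C[C@@H]1[C@H](C)C=C(O[Si](C(C)C)(C(C)C)C(C)C)C[C@@]1(C)C(=O)OCc2ccccc2
F5 | step 3 | enantiomer of 6 | I/C=C/[C@@H]1[C@H](C)C=C(O[Si](C(C)C)(C(C)C)C(C)C)C[C@@]1(C)C(=O)OCc2ccccc2
F6 | step 3 | enantiomer of 7 | C[Si](C)(C)C#C/C=C/[C@@H]1[C@H](C)C=C(O[Si](C(C)C)(C(C)C)C(C)C)C[C@@]1(C)C(=O)OCc2ccccc2
F7 | step 3 | enantiomer of 8 | C[Si](C)(C)C#C/C=C/[C@@H]1C(C)=CC(=O)C[C@@]1(C)C(=O)OCc2ccccc2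
F8 | step 3 | benzyl (1R,2R)-1,3-dimethyl-5-oxo-2-{(2R,3R)-3-[(trimethylsilyl)ethynyl]oxiran-2-yl}cyclohex-3-ene-1-carboxylate (diastereomer of 9) | C[Si](C)(C)C#C[C@H]2O[C@@H]2[C@@H]1C(C)=CC(=O)C[C@@]1(C)C(=O)OCc3ccccc3
F9 | step 8 | C2 epimer of 10, benzyl (1S,2S,5R)-5-hydroxy-1,3-dimethyl-2-{(2R,3R)-3-[(trimethylsilyl)ethynyl]oxiran-2-yl}cyclohex-3-ene-1-carboxylate | C[Si](C)(C)C#C[C@H]2O[C@@H]2[C@H]1C(C)=C[C@H](O)C[C@]1(C)C(=O)OCc3ccccc3
F10 | step 8 | chloroacetate of 10 at the C2 oxygen | C[Si](C)(C)C#C[C@H]2O[C@@H]2[C@H]1C(C)=C[C@@H](OC(=O)CCl)C[C@]1(C)C(=O)OCc3ccccc3
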